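Two questions stand between these runs and an answer for the set-ups.

the same everywhere: partner 0.144 M; rival reagent 0.216 M

| flask | starting material | protic impurity | remark | time |
|---|---|---|---|---|
| south-west | 0.18 M | 0.018 M | run made earlier |  |
| north-east | 0.18 M | 0.012 M | run made earlier |  |
| north-west | 0.18 M | 0.027 M | run made earlier |  |
| ochre | 0.18 M | 0.0180 M | a closed flask charged with all of it at once and left for 8.0 min | 8.0 min |
| violet | 0.18 M (fed, over 8.00 min) | 0.0180 M | all but starting material at the start; starting material goes in evenly over 8.00 min, the run ends at 8.0 min | 8.0 min |
| blue | 0.18 M | 0.0180 M | a single well-mixed tank run continuously and read at steady state, 8.0 min in it on average |  |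
| teal | 0.18 M | 0.0180 M | a tube with plug flow, the mixed feed as stated, residence time 8.0 min | 8.0 min |

| run | time / min | target / % | side product / % |
|---|---|---|---|
| south-west | 0.667 | 9.8 | 21.5 |
| south-west | 1.33 | 15.0 | 35.4 |
| south-west | 3.00 | 22.3 | 51.1 |
| south-west | 8.00 | 27.0 | 61.1 |
| north-east | 0.667 | 8.6 | 23.1 |
| north-east | 1.50 | 16.1 | 37.4 |
| north-east | 3.00 | 22.4 | 50.8 |
| north-east | 5.00 | 26.7 | 58.8 |
| north-west | 0.417 | 6.5 | 15.3 |
| north-west | 0.833 | 10.8 | 26.4 |
| north-west | 2.00 | 18.2 | 41.5 |
| north-west | 5.00 | 24.0 | 55.4 |

(scatter of a reading: 0.5 percentage points)

- the stated concentrations are those of everything mixed, before any reaction; amounts are the same in each set-up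
- the analysis behind the earlier runs scatters by 0.5 percentage points, standard deviation
- the feed brings no volume worth counting
- the earlier runs were made in a closed, stirred flask

- the set-up with the highest share of target in all that became target or side product, at the outlet or at the end ("none" if the first two lie within 2 percentage points) (ochre / violet / blue / teal / none)
- share of target in all that became target or side product, at the outlet or at the end, ochre
- share of target in all that became target or side product, at the outlet or at the end, violet
- share of target in all that became target or side product, at the outlet or at the end, blue
- share of target in all that became target or side product, at the outlet or at the end, teal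

First, does [starting material] enter the split between target and side product? In the south-west run, target over side product reads 0.424 at 1.33 min and 0.442 at 8.00 min, while what has formed climbs from 50.4% to 88.1%. So I take both routes as first order in [starting material], and it cancels from the ratio of their rates, leaving a constant s times [partner]/[rival].

Second, what is s, and how far can [partner]/[rival] move the split? I count target as partner used and side product as rival used. At the last south-west reading, the ln of partner's fall over the ln of rival's fall gives 0.579. This is my reading of the selectivity factor s, the rate constant to target over the rate constant to side product.

At the charge the ratio of rates is 0.386, a share of 27.8%. At that last south-west reading it is 0.521, a share of 34.2%, which is higher than at the charge. The share of what has formed in that run reads 30.6%, and ochre and teal repeat its history. The blue tank makes its whole product at its outlet ratio, so I expect blue somewhat above them.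

The forecast gives ochre 30.7%, violet 30%, blue 31.8%, teal 30.7%, best none, on the ground that “Since A cancels, selectivity depends only on how far partner and rival are consumed.” Its blue leads by 1.1 percentage points, less than the margin of 2 points.

The flask gives best none: ochre 30.8%, violet 30.0%, blue 31.9%, teal 30.8%.

    starting material + rival reagent → side product (k = 0.0360 L mol⁻¹ s⁻¹)
    starting material → decomposition product (k = 2.70 × 10⁻⁶ s⁻¹)
    starting material + partner → target (k = 0.0210 L mol⁻¹ s⁻¹)
    starting material + protic impurity → quenched substrate (k = 0.0900 L mol⁻¹ s⁻¹)

The route from starting material and protic impurity to quenched substrate makes no difference worth counting to the blue share. In the blue tank [partner] stands at 0.103 M and side product at 48.8% of the charge, which leaves [rival] at 0.128 M. With s at 0.579, the outlet ratio is 0.464, a share of 31.7%.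

The data come from a simulation with constants of no real substance, noise included.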